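**Strategy.** The target is numbered as a furo[3,4-c]furan: C1(Ar)–O2–C3H2–C3a(OH)–C4(Ar)–O5–C6H2–C6a(H). Ring C1/O2/C3/C3a/C6a holds a tertiary carbinol (C3a) next to an O–CH2 unit, the retron of an interrupted Feist–Benary annulation. Malondialdehyde and ethyl bromopyruvate are therefore joined in one catalytic asymmetric operation (aldol C6a–C3a, then O2–C3 alkylation) to a 3-hydroxy-2,3-dihydrofuran that carries no aryl group yet. Reduction and lactonisation close the second ring. Both aryl groups are then added to oxocarbenium ions of the cis-fused bicycle: veratrole from the convex face (exo, C1), and aryllithium then hydride (endo, C4).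

Key step: step 1

Assumption: malondialdehyde 1 is counted as commercial because its sodium enolate is sold and is acidified to the free dialdehyde just before use; the quinidine-derived catalyst is taken to give the (R)-carbinol 4, and if the sense proves opposite its quinine-derived pseudoenantiomer is used.

Step 1
Reactants: 1 malondialdehyde; 2 ethyl bromopyruvate
Product: 4 ethyl (3R)-4-formyl-3-hydroxy-2,3-dihydrofuran-3-carboxylate, via bromo aldol adduct 3 (not isolated)
Conditions: hydroquinidine 2,5-diphenyl-4,6-pyrimidinediyl diether, (DHQD)2PYR (10 mol %), 1,8-bis(dimethylamino)naphthalene (1.0 equiv), THF, −78 °C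
Reagents that add atoms: none
Why: Interrupted Feist–Benary reaction: the ammonium enolate of 1 adds through its central carbon to the ketone carbonyl of 2 (aldol, future C6a–C3a bond, giving 3), and the enolate oxygen of the resulting 2-substituted malondialdehyde then displaces bromide (future O2–C3 bond). The closest known reaction type is the cinchona-catalysed annulation of 1,3-cyclohexanediones, which are about as acidic as 1, with bromopyruvate esters. The dihydrofuran ring is closed by a 5-exo-tet O-alkylation. The only new stereocentre, the carbinol carbon, is set in the aldol step by the catalyst, whose protonated quinuclidine holds the enolate as an ion pair over one face of the ketone. The step needs attack at the carbonyl carbon before any substitution at CH2Br and no loss of water to the furan; the strongly electrophilic 2-oxo ester, the symmetry of 1 (either oxygen can close the ring) and the cold, acid-free medium should secure this.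

Step 2
Reactants: 4 ethyl (3R)-4-formyl-3-hydroxy-2,3-dihydrofuran-3-carboxylate
Product: 6 (6aR)-6a-hydroxy-6,6a-dihydro-1H,3H-furo[3,4-c]furan-1-one, via allylic alcohol 5 (not isolated)
Conditions: NaBH4, EtOH/THF, −40 → 0 °C; neutral work-up, Et3N-deactivated silica
Reagents that add atoms: none
Why: Sodium borohydride should reduce the vinylogous formyl group, the only aldehyde, well before the ester, and the primary alkoxide of 5 then lactonises onto the neighbouring ethyl ester (5-exo-trig transesterification), which closes the second ring without touching the carbinol stereocentre.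

Step 3
Reactants: 6 (6aR)-6a-hydroxy-6,6a-dihydro-1H,3H-furo[3,4-c]furan-1-one; 7 1,2-dimethoxybenzene
Product: 8 (3aS,4R,6aR)-4-(3,4-dimethoxyphenyl)-6a-hydroxytetrahydro-1H,3H-furo[3,4-c]furan-1-one
Conditions: 7 (5 equiv), TfOH (5 mol %), CH2Cl2, −60 °C
Reagents that add atoms: none
Why: Acid-catalysed Friedel–Crafts hydroarylation of a cyclic enol ether: protonation at the ring-fusion carbon can only give the cis-fused oxocarbenium ion, and veratrole attacks it para to a methoxy group from the convex face, so that H-3a is cis to the hydroxyl group and the aryl group is exo (4R), which is also the more stable arrangement.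

Step 4
Reactants: 8 (3aS,4R,6aR)-4-(3,4-dimethoxyphenyl)-6a-hydroxytetrahydro-1H,3H-furo[3,4-c]furan-1-one; 9 4-bromo-1,2-dimethoxybenzene
Product: 11 (1R,3aR,6aS)-1,4-bis(3,4-dimethoxyphenyl)tetrahydro-1H,3H-furo[3,4-c]furan-3a,4-diol (both C4 epimers), via 3,4-dimethoxyphenyllithium 10 (not isolated)
Conditions: 9 (2.4 equiv), n-BuLi (2.3 equiv), THF, −78 °C; then 8, −78 °C; then H2O
Reagents that add atoms: none
Why: Addition of an aryllithium to a lactone, which at −78 °C should stop at the lithium hemiketal as in C-aryl glycoside synthesis; the first equivalent only deprotonates the tertiary alcohol, and the new hemiketal centre need not be controlled because it becomes planar in step 5.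

Step 5
Reactants: 11 (1R,3aR,6aS)-1,4-bis(3,4-dimethoxyphenyl)tetrahydro-1H,3H-furo[3,4-c]furan-3a,4-diol
Product: 12 (1R,3aR,4R,6aS)-1,4-bis(3,4-dimethoxyphenyl)tetrahydro-1H,3H-furo[3,4-c]furan-3a(4H)-ol
Conditions: Et3SiH (3 equiv), BF3·OEt2 (2 equiv), CH2Cl2/MeCN, −78 → −40 °C; aq. NaHCO3
Reagents that add atoms: none
Why: Ionic hydrogenation of an aryl hemiketal: BF3·OEt2 forms the aryl-stabilised oxocarbenium ion and Et3SiH delivers hydride to its convex face, cis to the 3a-hydroxyl group, which sets C4 as R with the aryl group endo, while the dimethoxybenzylic ether at C1 should stay intact at this temperature.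

**Compound list**

1 | malondialdehyde (propanedial) | O=CCC=O | starting material
2 | ethyl bromopyruvate (ethyl 3-bromo-2-oxopropanoate) | CCOC(=O)C(=O)CBr | starting material
3 | ethyl (2S)-2-(bromomethyl)-3-formyl-2-hydroxy-4-oxobutanoate | CCOC(=O)[C@](O)(CBr)C(C=O)C=O | intermediate
4 | ethyl (3R)-4-formyl-3-hydroxy-2,3-dihydrofuran-3-carboxylate | CCOC(=O)[C@]1(O)COC=C1C=O | intermediate
5 | ethyl (3R)-3-hydroxy-4-(hydroxymethyl)-2,3-dihydrofuran-3-carboxylate | CCOC(=O)[C@]1(O)COC=C1CO | intermediate
6 | (6aR)-6a-hydroxy-6,6a-dihydro-1H,3H-furo[3,4-c]furan-1-one (C3a=C4 enol ether) | O=C1OCC2=COC[C@@]12O | intermediate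
7 | 1,2-dimethoxybenzene (veratrole) | COc1ccccc1OC | starting material
8 | (3aS,4R,6aR)-4-(3,4-dimethoxyphenyl)-6a-hydroxytetrahydro-1H,3H-furo[3,4-c]furan-1-one | O=C1OC[C@H]2[C@H](c3ccc(OC)c(OC)c3)OC[C@@]12O | intermediate
9 | 4-bromo-1,2-dimethoxybenzene | COc1ccc(Br)cc1OC | starting material
10 | 3,4-dimethoxyphenyllithium | [Li]c1ccc(OC)c(OC)c1 | intermediate
11 | (1R,3aR,6aS)-1,4-bis(3,4-dimethoxyphenyl)tetrahydro-1H,3H-furo[3,4-c]furan-3a,4-diol, both C4 epimers | COc1ccc(C2(O)OC[C@H]3[C@H](c4ccc(OC)c(OC)c4)OC[C@@]23O)cc1OC | intermediate
12 | (1R,3aR,4R,6aS)-1,4-bis(3,4-dimethoxyphenyl)tetrahydro-1H,3H-furo[3,4-c]furan-3a(4H)-ol (1-aryl exo, 4-aryl endo) | COc1ccc([C@H]2OC[C@H]3[C@H](c4ccc(OC)c(OC)c4)OC[C@@]23O)cc1OC | target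

**Total step count:** 5. **Longest linear sequence:** 5 steps (1 and 2 → 4 → 6 → 8 → 11 → 12).

**Steps most likely to fail**

Step 1. The very acidic dialdehyde may react outside the chiral ion pair, so that the facial selectivity of the aldol is poor, or substitution at CH2Br may come before the aldol. The fallback sets out from 1 and 2 and returns at 4, making the two bonds in separate known operations. Compound 1 is O-silylated (Me3SiCl, Et3N, Et2O) to (E)-3-(trimethylsilyloxy)prop-2-enal F1. A Mukaiyama aldol addition of F1 to 2 follows, catalysed by the complex of Cu(OTf)2 (divalent copper, 10 mol %) with a tert-butyl-bis(oxazoline) ligand of the enantiomeric series that gives the (S)-carbinol, in CH2Cl2 at −78 °C. The copper binds the 2-oxo ester as a chelate, and the product after desilylating work-up should be the bromo aldol 3, here isolated. K2CO3 in MeCN then closes the ring by O-alkylation to 4.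

Step 3. Protonation of 6 may be followed by loss of water and aromatisation to the furan, or the product may ionise at its new benzylic ether and take up a second arene. The fallback sets out from 6 and returns at 8 without any acid. A Heck–Matsuda arylation of 6 with 3,4-dimethoxybenzenediazonium tetrafluoroborate (Pd(OAc)2, divalent palladium, 5 mol %, NaOAc, MeCN, room temperature) should place the aryl group on the oxygen-bearing alkene carbon from the face of the hydroxyl group. Beta-hydride elimination towards the lactone CH2 should then give the enol lactone (4S,6aR)-4-(3,4-dimethoxyphenyl)-6a-hydroxy-6,6a-dihydro-1H,4H-furo[3,4-c]furan-1-one F2. Hydrogenation directed by the tertiary hydroxyl group ([Ir(cod)(PCy3)(py)]PF6, H2, CH2Cl2) then delivers H-3a cis to that group and gives 8.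

Step 5. Hydride delivery may be poorly face-selective, or the Lewis acid may open the dimethoxybenzylic ether at C1, which would then be reduced. The fallback sets out from 11 and returns at 12. Compound 11 is reduced through its open hydroxy ketone form with zinc borohydride, Zn(BH4)2 (Et2O, −20 °C). The zinc chelate between the ketone and the tertiary hydroxyl group should direct hydride to the side of the ring CH2 and give the triol (3R,4S,5R)-5-(3,4-dimethoxyphenyl)-3-[(R)-(3,4-dimethoxyphenyl)(hydroxy)methyl]-4-(hydroxymethyl)oxolan-3-ol F3. A Mitsunobu cyclodehydration (PPh3, DIAD, THF, 0 °C) then activates the primary hydroxyl group, which the benzylic hydroxyl displaces with its own configuration unchanged, to give 12.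

**Further compounds**

F1 | step 1 | (E)-3-(trimethylsilyloxy)prop-2-enal | C[Si](C)(C)O/C=C/C=O
F2 | step 3 | (4S,6aR)-4-(3,4-dimethoxyphenyl)-6a-hydroxy-6,6a-dihydro-1H,4H-furo[3,4-c]furan-1-one | O=C1OC=C2[C@H](c3ccc(OC)c(OC)c3)OC[C@@]12O
F3 | step 5 | (3R,4S,5R)-5-(3,4-dimethoxyphenyl)-3-[(R)-(3,4-dimethoxyphenyl)(hydroxy)methyl]-4-(hydroxymethyl)oxolan-3-ol | COc1ccc([C@@H](O)[C@]2(O)CO[C@@H](c3ccc(OC)c(OC)c3)[C@@H]2CO)cc1OC
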